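- Count the impurity against the catalyst before you give a stalled flask more time; the green flask, followed so far, is the case here.

| flask | substrate | free catalyst | impurity | temperature | remark | time |
|---|---|---|---|---|---|---|
| green | 0.020 M | 1 mM | 1.4 mM | 90 °C | the very flask that is asked about, followed so far |  |
| grey | 0.020 M | 1 mM | 2.1 mM | 96 °C | run made earlier |  |
| flask | 0.020 M | 1.0 mM | 1.4 mM | 90 °C |  | 8.0 d |

green run (percent of the substrate charged)

| time / d | product / % | substrate / % |
|---|---|---|
| 0.833 | 13.7 | 84.6 |
| 1.67 | 21.0 | 80.0 |
| 3.00 | 24.3 | 75.6 |
| 4.00 | 24.5 | 74.3 |
| 5.00 | 26.7 | 74.2 |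
| 6.00 | 26.4 | 73.0 |

grey run (percent of the substrate charged)

| time / h | product / % | substrate / % |
|---|---|---|
| 6.00 | 8.0 | 91.0 |
| 15.0 | 11.7 | 86.5 |
| 20.0 | 13.8 | 86.2 |
| 30.0 | 14.9 | 84.8 |
| 40.0 | 14.7 | 85.9 |
| 50.0 | 14.4 | 85.7 |

(each reading ± 0.5 percentage points)

- product that was removed still counts
- additions bring no volume worth counting

- Sunday's: at 8.0 d add free catalyst, 100% of the amount charged, then wait 15 d
- Thursday's: at 8.0 d raise the temperature by 15 K, then wait 15 d
- Wednesday's: change nothing and wait 15 d more
- Tuesday's: at 8.0 d take out 90% of the product then present, then wait 15 d

- product, in percent of the substrate first charged, at 8.0 d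
- the remedy with the largest gain of product, or "none" below 2 percentage points (Sunday's / Thursday's / Wednesday's / Tuesday's / none)
- product present, with what was taken out counted in, in percent of the substrate first charged, after Thursday's
- product present, with what was taken out counted in, in percent of the substrate first charged, after Tuesday's

- The bench rule says that a catalyst comes back after each round, so a slow flask finishes if you wait. The green flask needs 20.0 rounds per catalyst charged, but its last reading stands at 5.28 rounds, and its last two product readings differ by 0.3 percentage points against a scatter of 0.5 points.
- The rule stops where the impurity can take up the catalyst. The poison ratio, impurity charged divided by catalyst charged, is 1.40 in the green flask. Assume that one impurity removes one catalyst for good: the border then lies at a ratio of 1, and above it the impurity charged outnumbers the catalyst charged.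
- The grey run has a ratio of 2.10 and its last reading is 14.4%, lower than the green flask's 26.4%, but the grey run was also hotter, so this comparison mixes two settings.
- Your reckoning for the green flask follows. Because the impurity exceeds the catalyst, product stays near the mean of the last two readings, 26.6%, under Wednesday's, Thursday's and Tuesday's alike. Sunday's brings the ratio over the catalyst charged in total to 0.700, so the catalyst charged in total outnumbers the impurity charged and the 73.0% of substrate last read can turn. Choose Sunday's.
- The forecast gives 26.7% now, Sunday's as the best remedy, and 27.2% after Thursday's and 27.2% after Tuesday's, on the ground that “Impurity exceeds catalyst, so all the catalyst dies”.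
- The simulated green flask gives 26.4% now and Sunday's as the best remedy, with a gain of 74 points; Thursday's ends at 26.5% and Tuesday's at 26.5%.

    substrate + free catalyst → catalyst intermediate A (k = 3170 L mol⁻¹ h⁻¹, Ea = 55.0 kJ mol⁻¹)
    catalyst intermediate A → catalyst intermediate B (k = 0.474 h⁻¹, Ea = 122 kJ mol⁻¹)
    catalyst intermediate B → free catalyst + product (k = 0.781 h⁻¹, Ea = 102 kJ mol⁻¹)
    free catalyst + impurity → spent catalyst (k = 12900 L mol⁻¹ h⁻¹, Ea = 54.0 kJ mol⁻¹)
    (constants at 90 °C)

- The poison ratio puts the spare impurity at 28.6% of its charge, and the green flask holds 29% at 8.00 d, with spent catalyst at 99.9%. The neighbour charged with 0.0025 M of free catalyst, otherwise unchanged, has a ratio of 0.560, with impurity below catalyst. At 8.00 d it holds impurity 0%, free catalyst 44.0%, spent catalyst 56.0% and product 100%.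

All runs are calculated with made-up constants, and the scatter is random.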